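Retrosynthesis: the side chain is cut at C13=C14 (olefination) and C9–C11 (Michael addition), C17 at C8=C17 (methylenation); ring B is then cut at C6–C7 and C9–C10 into the bis-silyl dienolate of methyl acetoacetate (15) and the ring-A allylic lactone 14.
Forward: ring A is made first from an arene (Birch reduction–alkylation, iodolactonisation), ring B is closed on it in one [3+3] annulation, then the side chain and the exocyclic methylene are added.
Enabling feature: the axial C19 carboxyl on C4 of ring A is 1,3-diaxial to C10. Tied back as the 19→10 lactone it makes C6–C5–C10 an allyl cation precursor, then relays C5–H and the C9–C10 bond with the natural configuration and is released as the free acid.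
Stereochemistry: C4 from auxiliary-controlled enolate methylation; C3 by hydride addition to the rigid iodolactone; C5 and C10 in the key step; C9 by equilibration next to the C8 ketone; 13E from the olefination.

Key step: step 7

Assumption: (S)-4 is taken to give the C4 configuration drawn in 8 and 9, as in the parent 2-methoxybenzamide series; if the sense is opposite, (R)-4 is used instead. Labdane numbering (C1–C20) is used for all ring compounds.

Step 1
Reactants: 1 3-bromo-6-methoxy-2-methylbenzoic acid; 2 trimethylboroxine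
Product: 3 6-methoxy-2,3-dimethylbenzoic acid
Conditions: Pd(dppf)Cl2 (5 mol%), K2CO3, dioxane/H2O, 100 °C; HCl work-up
Reagents that add atoms: trimethylboroxine (2), CB1OB(C)OB(C)O1
Why: Suzuki–Miyaura cross-coupling of the aryl bromide with the methylboron reagent should proceed on the carboxylate salt and installs the future C20 methyl next to the future C6 methyl.

Step 2
Reactants: 3 6-methoxy-2,3-dimethylbenzoic acid; 4 (S)-2-(methoxymethyl)pyrrolidine
Product: 6 (6-methoxy-2,3-dimethylphenyl)[(2S)-2-(methoxymethyl)pyrrolidin-1-yl]methanone, via acid chloride 5 (not isolated)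
Conditions: (COCl)2, DMF (cat.), CH2Cl2, 0 → 23 °C; then 4, Et3N, CH2Cl2, 0 → 23 °C
Reagents that add atoms: (S)-2-(methoxymethyl)pyrrolidine (4), COC[C@@H]1CCCN1
Why: Acyl chloride formation followed by amidation is the standard way to acylate a secondary amine with a 2,6-disubstituted benzoic acid and introduces the prolinol-ether auxiliary without touching its stereocentre.

Step 3
Reactants: 6 (6-methoxy-2,3-dimethylphenyl)[(2S)-2-(methoxymethyl)pyrrolidin-1-yl]methanone; 7 iodomethane
Product: 9 [(2S)-2-(methoxymethyl)pyrrolidin-1-yl][(1R)-1,2,3-trimethyl-6-oxocyclohex-2-en-1-yl]methanone, via methyl enol ether 8 (not isolated)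
Conditions: K, NH3 (l)/THF, t-BuOH (1 equiv), −78 °C; then MeI, −78 °C; NH4Cl; then 1 M HCl, MeOH, 23 °C
Reagents that add atoms: iodomethane (7), CI; water, O
Why: Birch reduction–alkylation of the chiral benzamide reduces the ipso and para carbons to a potassium amide enolate that is chelated by the auxiliary ether and methylated on the face away from its CH2OMe arm, which sets quaternary C4, and mild acid then hydrolyses the enol ether to the C3 ketone while the C5=C10 alkene cannot move into conjugation past quaternary C4.

Step 4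
Reactants: 9 [(2S)-2-(methoxymethyl)pyrrolidin-1-yl][(1R)-1,2,3-trimethyl-6-oxocyclohex-2-en-1-yl]methanone
Product: 10 8-iodo-1,5,8-trimethyl-6-oxabicyclo[3.2.1]octane-2,7-dione (ring A as 5α-iodo-3-oxo-19,10β-olide)
Conditions: I2, NaHCO3, THF/H2O (1:1), 23 °C, dark; Na2S2O3 work-up
Reagents that add atoms: iodine, II; water, O
Why: Iodolactonisation of the β,γ-unsaturated amide closes the γ-lactone in a 5-endo mode with the amide oxygen adding to tertiary C10 anti to the iodonium ion (I on C5 α, O on C10 β, both fixed by C4), and hydrolysis of the iminium ether releases the auxiliary.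

Step 5
Reactants: 10 8-iodo-1,5,8-trimethyl-6-oxabicyclo[3.2.1]octane-2,7-dione
Product: 11 2-hydroxy-8-iodo-1,5,8-trimethyl-6-oxabicyclo[3.2.1]octan-7-one (3α-hydroxy-5α-iodo-19,10β-olide)
Conditions: L-Selectride, THF, −78 °C; NH4Cl work-up
Reagents that add atoms: none
Why: Hydride reduction of a cyclohexanone with a 1,3-diaxial substituent: the axial C5 iodine blocks the α face, so the bulky borohydride should add from the β (equatorial) side and give the axial 3α-alcohol.

Step 6
Reactants: 11 2-hydroxy-8-iodo-1,5,8-trimethyl-6-oxabicyclo[3.2.1]octan-7-one; 12 acetic anhydride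
Product: 14 1,5-dimethyl-8-methylidene-7-oxo-6-oxabicyclo[3.2.1]octan-2-yl acetate (3α-acetoxy-19,10β-olide with C5=C6 methylene), via hydroxy methylene lactone 13 (not isolated)
Conditions: DBU (3 equiv), THF, 50 °C; then Ac2O, DMAP (cat.), 23 °C
Reagents that add atoms: acetic anhydride (12), CC(=O)OC(C)=O
Why: E2 dehydroiodination of the tertiary iodide can only take a hydrogen from the C6 methyl and so gives the exocyclic C5=C6 methylene, after which DMAP-catalysed acylation caps the hindered axial alcohol.

Step 7
Reactants: 14 1,5-dimethyl-8-methylidene-7-oxo-6-oxabicyclo[3.2.1]octan-2-yl acetate; 15 1-methoxy-1,3-bis(trimethylsilyloxy)buta-1,3-diene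
Product: 18 methyl 3α-acetoxy-19-carboxy-8-oxo-decalin-9-carboxylate (methyl 6-acetoxy-5-carboxy-5,8a-dimethyl-2-oxodecahydronaphthalene-1-carboxylate; 5α-H and 10β-Me), via seco keto ester acid 16 (not isolated), via saturated keto ester lactone 17 (not isolated)
Conditions: SnCl4 (2.5 equiv), CH2Cl2, −78 °C, add 15; then MeOH (2 equiv), −78 → 23 °C; H2O work-up
Reagents that add atoms: 1-methoxy-1,3-bis(trimethylsilyloxy)buta-1,3-diene (15), COC(O[Si](C)(C)C)=CC(O[Si](C)(C)C)=C
Why: Proposed new method: SnCl4 ionises the tertiary allylic C10–O bond of lactone 14 to the C6–C5–C10 allyl cation (carboxylate held on tin), and the terminal carbon of silyl dienolate 15 attacks the unhindered C6 end (vinylogous Mukaiyama-type allylic alkylation) to give 16 with a tetrasubstituted C5=C10 alkene. MeOH then frees the β-keto ester enol and the acid, a proton adds to C5 while the axial C19 carboxyl captures C10 from the β face (lactone 17), and re-ionisation lets the enol carbon C9 attack C10 from the α face, closing ring B in a 6-endo-trig cation–olefin mode (formally a 6-exo-tet displacement at C10 of 17) and leaving the free C19 acid. The closest known reactions are the Lewis-acid allylation of silyl dienolates and the SnCl4-mediated β-keto-ester-terminated cyclisation of 2-(cyclohexenyl)ethyl keto esters to trans-decalins; only their merger through a lactone relay is new. C5 (H α) is set by anti addition of H and carboxylate across C5=C10 and by the axial 3α-acetoxy group, which keeps the C6 chain equatorial under the reversible conditions; C10 (Me β) follows from inversion at the lactone C–O bond, so the ring fusion is trans; C9 is epimerisable and is reset later. The step needs attack at C6 and not C10 in the first bond (sterics at the quaternary end) and C- over O-cyclisation in the second (enol-ether and lactone formation are reversible under SnCl4, C–C bond formation is not).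

Step 8
Reactants: 18 methyl 3α-acetoxy-19-carboxy-8-oxo-decalin-9-carboxylate; 19 methyl vinyl ketone
Product: 20 methyl 6-acetoxy-5-carboxy-5,8a-dimethyl-2-oxo-1-(3-oxobutyl)decahydronaphthalene-1-carboxylate (9α-oxobutyl and 9β-CO2Me)
Conditions: FeCl3·6H2O (10 mol%), methyl vinyl ketone (3 equiv), CH2Cl2, 23 °C
Reagents that add atoms: methyl vinyl ketone (19), C=CC(C)=O
Why: Iron(III)-catalysed Michael addition of the β-keto ester to methyl vinyl ketone needs no base and should form the C9–C11 bond from the α face opposite the axial C10 methyl, the configuration of quaternary C9 being erased again in step 10.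

Step 9
Reactants: 20 methyl 6-acetoxy-5-carboxy-5,8a-dimethyl-2-oxo-1-(3-oxobutyl)decahydronaphthalene-1-carboxylate; 21 triethyl phosphonoacetate
Product: 22 ethyl (E)-5-[6-acetoxy-5-carboxy-1-(methoxycarbonyl)-5,8a-dimethyl-2-oxodecahydronaphthalen-1-yl]-3-methylpent-2-enoate
Conditions: NaH (3.2 equiv), 21 (2.1 equiv), THF, 0 → 23 °C; aq. HCl work-up; chromatography
Reagents that add atoms: triethyl phosphonoacetate (21), CCOC(=O)CP(=O)(OCC)OCC
Why: Horner–Wadsworth–Emmons olefination should be selective for the unhindered C13 methyl ketone over the neopentyl C8 ketone and give mainly the 13E enoate, the minor 13Z isomer being removed by chromatography.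

Step 10
Reactants: 22 ethyl (E)-5-[6-acetoxy-5-carboxy-1-(methoxycarbonyl)-5,8a-dimethyl-2-oxodecahydronaphthalen-1-yl]-3-methylpent-2-enoate
Product: 23 3α-acetoxy-15-ethoxy-8,15-dioxo-17-norlabd-13E-en-19-oic acid
Conditions: LiCl, DMSO, H2O (2 equiv), 150 °C; aq. HCl work-up
Reagents that add atoms: none
Why: Krapcho dealkoxycarbonylation (chloride demethylation, loss of CO2) removes the activating ester, and the C9 enolate is protonated to the thermodynamically preferred equatorial 9β side chain (9α-H), which stays epimerisable next to the C8 ketone.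

Step 11
Reactants: 23 3α-acetoxy-15-ethoxy-8,15-dioxo-17-norlabd-13E-en-19-oic acid; 24 dibromomethane
Product: 25 3α-acetoxy-15-ethoxy-15-oxolabda-8(17),13E-dien-19-oic acid
Conditions: Zn, CH2Br2, TiCl4, THF/CH2Cl2, 0 → 23 °C
Reagents that add atoms: dibromomethane (24), BrCBr
Why: Takai–Lombardo methylenation with the non-basic zinc–titanium methylene reagent should convert the hindered, enolisable C8 ketone into the 8(17) methylene without epimerising C9 and leave the esters and the carboxylate alone.

Step 12
Reactants: 25 3α-acetoxy-15-ethoxy-15-oxolabda-8(17),13E-dien-19-oic acid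
Product: 26 3α,15-dihydroxylabda-8(17),13E-dien-19-oic acid
Conditions: DIBAL-H (6 equiv), CH2Cl2, −78 → 0 °C; Rochelle salt work-up
Reagents that add atoms: none
Why: DIBAL-H reduces the conjugated ethyl ester by 1,2-addition to the allylic alcohol and cleaves the acetate, while the hindered axial C19 carboxylate (as its aluminium salt) should not be reduced at low temperature.

Step 13
Reactants: 26 3α,15-dihydroxylabda-8(17),13E-dien-19-oic acid; 12 acetic anhydride
Product: 27 3α,15-diacetoxylabda-8(17),13E-dien-19-oic acid
Conditions: Ac2O, pyridine, DMAP (cat.), 23 °C; aq. NaHCO3, then dilute HCl work-up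
Reagents that add atoms: acetic anhydride (12), CC(=O)OC(C)=O
Why: DMAP-catalysed acetylation esterifies both hydroxyl groups, and the mixed anhydride formed at C19 is hydrolysed back to the acid in the aqueous work-up.

Step 14
Reactants: 27 3α,15-diacetoxylabda-8(17),13E-dien-19-oic acid
Product: 28 3α-acetoxy-15-hydroxylabda-8(17),13E-dien-19-oic acid (target; 3R,4R,5R,9S,10R)
Conditions: Candida antarctica lipase B (immobilised), n-BuOH (5 equiv), MTBE, 40 °C
Reagents that add atoms: none
Why: Lipase-catalysed transesterification should remove only the unhindered primary allylic acetate, because the axial 3α-acetate next to quaternary C4 does not fit the active site.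

Compound list
1 | 3-bromo-6-methoxy-2-methylbenzoic acid | COc1ccc(Br)c(C)c1C(=O)O | starting material
2 | trimethylboroxine | CB1OB(C)OB(C)O1 | starting material
3 | 6-methoxy-2,3-dimethylbenzoic acid | COc1ccc(C)c(C)c1C(=O)O | intermediate
4 | (S)-2-(methoxymethyl)pyrrolidine | COC[C@@H]1CCCN1 | starting material
5 | 6-methoxy-2,3-dimethylbenzoyl chloride (not isolated) | COc1ccc(C)c(C)c1C(Cl)=O | intermediate
6 | (6-methoxy-2,3-dimethylphenyl)[(2S)-2-(methoxymethyl)pyrrolidin-1-yl]methanone | COc1ccc(C)c(C)c1C(=O)N1CCC[C@H]1COC | intermediate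
7 | iodomethane | CI | starting material
8 | [(1R)-2-methoxy-1,5,6-trimethylcyclohexa-2,5-dien-1-yl][(2S)-2-(methoxymethyl)pyrrolidin-1-yl]methanone (not isolated) | COC1=CCC(C)=C(C)[C@@]1(C)C(=O)N1CCC[C@H]1COC | intermediate
9 | [(2S)-2-(methoxymethyl)pyrrolidin-1-yl][(1R)-1,2,3-trimethyl-6-oxocyclohex-2-en-1-yl]methanone | CC1=C(C)[C@@](C)(C(=O)N2CCC[C@H]2COC)C(=O)CC1 | intermediate
10 | 8-iodo-1,5,8-trimethyl-6-oxabicyclo[3.2.1]octane-2,7-dione; ring A as 5α-iodo-3-oxo-19,10β-olide, iodine trans to the lactone oxygen | C[C@]1(I)[C@@]2(C)CCC(=O)[C@]1(C)C(=O)O2 | intermediate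
11 | 2-hydroxy-8-iodo-1,5,8-trimethyl-6-oxabicyclo[3.2.1]octan-7-one; 3α-hydroxy-5α-iodo-19,10β-olide | C[C@]1(I)[C@@]2(C)CC[C@@H](O)[C@]1(C)C(=O)O2 | intermediate
12 | acetic anhydride | CC(=O)OC(C)=O | starting material
13 | 2-hydroxy-1,5-dimethyl-8-methylidene-6-oxabicyclo[3.2.1]octan-7-one; 3α-hydroxy-19,10β-olide with C5=C6 methylene (not isolated) | C=C1[C@@]2(C)CC[C@@H](O)[C@]1(C)C(=O)O2 | intermediate
14 | 1,5-dimethyl-8-methylidene-7-oxo-6-oxabicyclo[3.2.1]octan-2-yl acetate; 3α-acetoxy-19,10β-olide with C5=C6 methylene | C=C1[C@@]2(C)CC[C@@H](OC(C)=O)[C@]1(C)C(=O)O2 | intermediate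
15 | 1-methoxy-1,3-bis(trimethylsilyloxy)buta-1,3-diene | COC(O[Si](C)(C)C)=CC(O[Si](C)(C)C)=C | starting material
16 | (1R,6R)-6-acetoxy-2-(5-methoxy-3,5-dioxopentyl)-1,3-dimethylcyclohex-2-ene-1-carboxylic acid (not isolated) | COC(=O)CC(=O)CCC1=C(C)CC[C@@H](OC(C)=O)[C@]1(C)C(=O)O | intermediate
17 | methyl 5-(2-acetoxy-1,5-dimethyl-7-oxo-6-oxabicyclo[3.2.1]octan-8-yl)-3-oxopentanoate; 3α-acetoxy-5α-H-19,10β-olide (not isolated) | COC(=O)CC(=O)CC[C@@H]1[C@@]2(C)CC[C@@H](OC(C)=O)[C@]1(C)C(=O)O2 | intermediate
18 | methyl 6-acetoxy-5-carboxy-5,8a-dimethyl-2-oxodecahydronaphthalene-1-carboxylate; 3α-OAc, 4β-COOH, 5α-H, 10β-Me, 8-oxo, 9β-CO2Me | O=C1CC[C@@H]2[C@](C)(CC[C@@H](OC(C)=O)[C@]2(C)C(=O)O)[C@H]1C(=O)OC | intermediate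
19 | methyl vinyl ketone | C=CC(C)=O | starting material
20 | methyl 6-acetoxy-5-carboxy-5,8a-dimethyl-2-oxo-1-(3-oxobutyl)decahydronaphthalene-1-carboxylate; 9α-oxobutyl, 9β-CO2Me | O=C1CC[C@@H]2[C@](C)(CC[C@@H](OC(C)=O)[C@]2(C)C(=O)O)[C@]1(C(=O)OC)CCC(C)=O | intermediate
21 | triethyl phosphonoacetate | CCOC(=O)CP(=O)(OCC)OCC | starting material
22 | ethyl (E)-5-[6-acetoxy-5-carboxy-1-(methoxycarbonyl)-5,8a-dimethyl-2-oxodecahydronaphthalen-1-yl]-3-methylpent-2-enoate | O=C1CC[C@@H]2[C@](C)(CC[C@@H](OC(C)=O)[C@]2(C)C(=O)O)[C@]1(C(=O)OC)CC/C(C)=C/C(=O)OCC | intermediate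
23 | 3α-acetoxy-15-ethoxy-8,15-dioxo-17-norlabd-13E-en-19-oic acid | O=C1CC[C@@H]2[C@](C)(CC[C@@H](OC(C)=O)[C@]2(C)C(=O)O)[C@H]1CC/C(C)=C/C(=O)OCC | intermediate
24 | dibromomethane | BrCBr | starting material
25 | 3α-acetoxy-15-ethoxy-15-oxolabda-8(17),13E-dien-19-oic acid | C=C1CC[C@@H]2[C@](C)(CC[C@@H](OC(C)=O)[C@]2(C)C(=O)O)[C@H]1CC/C(C)=C/C(=O)OCC | intermediate
26 | 3α,15-dihydroxylabda-8(17),13E-dien-19-oic acid | C=C1CC[C@@H]2[C@](C)(CC[C@@H](O)[C@]2(C)C(=O)O)[C@H]1CC/C(C)=C/CO | intermediate
27 | 3α,15-diacetoxylabda-8(17),13E-dien-19-oic acid | C=C1CC[C@@H]2[C@](C)(CC[C@@H](OC(C)=O)[C@]2(C)C(=O)O)[C@H]1CC/C(C)=C/COC(C)=O | intermediate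
28 | 3α-acetoxy-15-hydroxylabda-8(17),13E-dien-19-oic acid | C=C1CC[C@@H]2[C@](C)(CC[C@@H](OC(C)=O)[C@]2(C)C(=O)O)[C@H]1CC/C(C)=C/CO | target

Total step count: 14. Longest linear sequence: 14 steps (1 → 28); all other inputs are purchased.

Steps most likely to fail

Step 7. The cascade may stall after the first C–C bond: the C10 cation can be held as lactone 17, or O-alkylated by the keto-ester enol faster than it is C-alkylated, and C5 may be protonated with poor facial control. The fallback sets out from 14 and comes back at 18 in separate stages with isolated intermediates. Catalytic TMSOTf in CH2Cl2 at −78 °C effects only the allylic substitution of 14 by 15, and 16 is isolated after mild acidic work-up. TsOH in CH2Cl2 closes 16 to lactone 17 under equilibrating conditions. TMSOTf/Et3N converts 17 into the trimethylsilyl enol ether of lactone 17 F1. TiCl4 at −78 → 0 °C then ionises the tertiary lactone C–O bond and the preformed silyl enol ether is alkylated at C9 (aprotic Lewis-acid α-tert-alkylation of a silyl enol ether), giving 18 after aqueous work-up.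

Step 3. Facial discrimination in the methylation of the twisted 2,6-disubstituted benzamide enolate may be incomplete, or the electron-rich ring may be reduced sluggishly. The fallback sets out from 3 and comes back at 9 by separating diastereomers instead of relying on auxiliary control. Birch reduction–methylation of the free acid 3 (Li, NH3/THF; MeI) gives racemic 6-methoxy-1,2,3-trimethylcyclohexa-2,5-diene-1-carboxylic acid F2. Its acid chloride (1-chloro-N,N,2-trimethylprop-1-en-1-amine, neutral conditions) is coupled with 4 to give 8 together with the C4-epimer of 8 F3. The two amides are separated by chromatography, and 8 is hydrolysed with 1 M HCl/MeOH to 9.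

Step 8. Conjugate addition at the neopentyl-like C9 may be slow and lose out to polymerisation of the enone. The fallback sets out from 18 and comes back at 20 by the Wichterle reaction. The disodium salt of 18 (NaH, 2 equiv, DMF) is alkylated at C9 with 1,3-dichlorobut-2-ene (CC(Cl)=CCCl) to the C9-(3-chlorobut-2-enyl) keto ester F4. Its vinyl chloride is then hydrolysed with Hg(OAc)2 in formic acid to the methyl ketone 20.

Further compounds
F1 | step 7 | trimethylsilyl enol ether of lactone 17 | COC(=O)C=C(O[Si](C)(C)C)CC[C@@H]1[C@@]2(C)CC[C@@H](OC(C)=O)[C@]1(C)C(=O)O2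
F2 | step 3 | racemic 6-methoxy-1,2,3-trimethylcyclohexa-2,5-diene-1-carboxylic acid | COC1=CCC(C)=C(C)C1(C)C(=O)O
F3 | step 3 | C4-epimer of 8 | COC1=CCC(C)=C(C)[C@]1(C)C(=O)N1CCC[C@H]1COC
F4 | step 8 | C9-(3-chlorobut-2-enyl) keto ester | O=C1CC[C@@H]2[C@](C)(CC[C@@H](OC(C)=O)[C@]2(C)C(=O)O)[C@]1(C(=O)OC)CC=C(C)Cl
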